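Atom labels: the ring carbon that carries the benzoyloxymethyl carbon C7 is C1, the olefinic CH is C2, and the four carbinol carbons follow as C3–C6 (ester on O5). In the six-membered ring the oxygens on C3 and C6 sit 1,4 to each other, which betrays a toluquinone-type core. The anti-disposed O4 hydroxyl and O5 ester betray a C4–C5 oxirane cleaved at C5. The plan therefore hinges on epoxidising the C4=C5 bond of a planar, achiral quinone monoketal (ketone at C3, dimethyl ketal at C6, silyl ether on O7) on one enantioface. That single operation makes two C–O bonds, the oxirane and stereocentres C4 and C5; the remaining centres are relayed from them.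

Key step: step 4

Assumption: N-benzylcinchonidinium chloride is taken to leave open the enantioface of the dienone that leads to the (4S,5R)-oxirane. If it favours the antipode, the pseudoenantiomeric N-benzylcinchoninium chloride takes its place and nothing else changes.

Configuration check: the target is (3R,4R,5R,6R). O3 and O4 lie on one ring face (the lower face below) and O5 and O6 on the other (upper face), so the relationships are 3,4-cis, 4,5-trans and 5,6-cis. A lower-face (4S,5R)-oxirane maps onto this pattern.

Design remarks:
- The silyl ether serves only the strongly basic steps 2 and 4. It is exchanged for the final O7 benzoate directly after the key step, while O7 is the only hydroxyl present. No polyol then has to be acylated selectively, and the migration-prone O5 benzoate sees only one further step.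
- An undirected small hydride is avoided at C6. Axial attack on the half-chair with O4 and O5 equatorial would give the 5,6-trans epimer, so hydride is delivered from a boron held on the lower-face hydroxyl.

Step 1
Reactants: 1 2,5-dimethoxybenzyl alcohol; 2 tert-butyldimethylsilyl chloride
Product: 3 tert-butyl[(2,5-dimethoxybenzyl)oxy]dimethylsilane
Conditions: TBSCl, imidazole, DMF, rt
Reagents that add atoms: tert-butyldimethylsilyl chloride, CC(C)(C)[Si](C)(C)Cl
Why: Imidazole-promoted O-silylation of a primary benzylic alcohol is routine, and the alkyl TBS ether tolerates the methanolic KOH of step 2 and the aqueous NaOH of step 4, which an ester on O7 would not.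

Step 2
Reactants: 3 tert-butyl[(2,5-dimethoxybenzyl)oxy]dimethylsilane
Product: 4 tert-butyldimethyl[(3,3,6,6-tetramethoxycyclohexa-1,4-dien-1-yl)methoxy]silane (quinone bisketal)
Conditions: Pt anode, Pt cathode, undivided cell, constant current, 1% KOH in MeOH, 0 °C
Reagents that add atoms: methanol, CO
Why: Anodic dimethoxylation of a 1,4-dimethoxyarene (two electron-transfer/methoxide-capture events at the ipso carbons C3 and C6) is the standard entry to quinone bisketals, creates no stereocentre and leaves an alkyl silyl ether untouched in cold basic methanol.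

Step 3
Reactants: 4 quinone bisketal
Product: 5 3-[(tert-butyldimethylsilyloxy)methyl]-4,4-dimethoxycyclohexa-2,5-dien-1-one (target numbering: C3 ketone, C6 ketal)
Conditions: 2% aq AcOH, acetone, 0 °C to rt
Reagents that add atoms: water, O
Why: Regioselective acid-catalysed monohydrolysis of a quinone bisketal: ionisation at C3 gives a methoxy-stabilised pentadienyl cation whose charge reaches the alkyl-bearing carbon C1, ionisation at the more crowded C6 gains nothing from that substituent, the electron-poor dienone formed resists loss of the second ketal, and TBS survives dilute acetic acid.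

Step 4
Reactants: 5 dienone monoketal
Product: 7 tert-butyl{[(4S,5R)-4,5-epoxy-6,6-dimethoxy-3-oxocyclohex-1-en-1-yl]methoxy}dimethylsilane, via C5 tert-butylperoxy dienolate 6 (not isolated)
Conditions: t-BuOOH (70% aq), N-benzylcinchonidinium chloride (10 mol %), 1 M aq NaOH, toluene, 0 °C to rt
Reagents that add atoms: tert-butyl hydroperoxide, CC(C)(C)OO
Why: This is a Weitz–Scheffer nucleophilic epoxidation run under chiral phase-transfer catalysis, a reaction class already practised on quinone monoketals and cyclic enones. t-BuOO−, carried into toluene as a tight ion pair with the cinchonidinium cation, adds in a conjugate sense to the unsubstituted β-carbon C5 and gives dienolate 6. The oxirane then closes by 3-exo-tet attack of the enolate carbon C4 on the proximal peroxide oxygen with loss of tert-butoxide. C5 is set by the enantioface that the chiral cation leaves open on the flat substrate, and C4 follows necessarily because a three-membered ring can only be cis-fused to the six-membered ring. Site selectivity for C4=C5 over C1=C2 is secured by the fully substituted β-carbon C1, and the C6 ketal keeps a second enone from competing and blocks aromatisation. Silyl ether and ketal are inert to aqueous NaOH, so enantioface selection is the only open question.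

Step 5
Reactants: 7 epoxy enone monoketal (TBS ether)
Product: 8 (4S,5R)-4,5-epoxy-1-(hydroxymethyl)-6,6-dimethoxycyclohex-1-en-3-one
Conditions: Bu4NF/AcOH (1:1), THF, 0 °C to rt
Reagents that add atoms: none
Why: Fluoride-induced desilylation buffered with acetic acid stays close to neutral, so the oxirane, the enone and the dimethyl ketal are left alone and C4 and C5 are not touched.

Step 6
Reactants: 8 primary alcohol; 9 benzoyl chloride
Product: 10 [(4S,5R)-4,5-epoxy-6,6-dimethoxy-3-oxocyclohex-1-en-1-yl]methyl benzoate
Conditions: BzCl, pyridine, CH2Cl2, 0 °C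
Reagents that add atoms: benzoyl chloride, O=C(Cl)c1ccccc1
Why: Pyridine-mediated acylation of the only hydroxyl present installs the final O7 benzoate without any site-selectivity issue, and the ester is expected to be crystalline, which offers a point for enantiomeric enrichment and a check of absolute configuration.

Step 7
Reactants: 10 epoxy enone monoketal (O7 benzoate)
Product: 11 [(3R,4R,5R)-4,5-epoxy-3-hydroxy-6,6-dimethoxycyclohex-1-en-1-yl]methyl benzoate (OH cis to the oxirane)
Conditions: NaBH4, CeCl3·7H2O, MeOH, −78 °C
Reagents that add atoms: none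
Why: Luche 1,2-reduction attacks only the C3 carbonyl carbon, from the upper face opposite the adjacent oxirane oxygen, which places O3 on the lower face cis to the oxirane (3R), while benzoate, ketal and oxirane are inert at this temperature.

Step 8
Reactants: 11 cis-epoxy alcohol ketal
Product: 12 [(3R,4R,5R)-4,5-epoxy-3-hydroxy-6-oxocyclohex-1-en-1-yl]methyl benzoate
Conditions: TsOH·H2O (10 mol %), acetone/H2O (10:1), rt
Reagents that add atoms: water, O
Why: Acid-catalysed hydrolysis of an allylic dimethyl ketal runs through an oxocarbenium ion stabilised by the C1=C2 bond under conditions too mild to open the electron-poor oxirane or to ionise C3–OH, so the three stereocentres are carried over unchanged.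

Step 9
Reactants: 12 epoxy hydroxy enone; 13 benzoic acid
Product: 14 [(3R,4R,5S)-5-benzoyloxy-3,4-dihydroxy-6-oxocyclohex-1-en-1-yl]methyl benzoate
Conditions: PhCO2H, Ti(OiPr)4 (1.5 equiv), CH2Cl2, rt; aq tartaric acid work-up
Reagents that add atoms: benzoic acid, OC(=O)c1ccccc1
Why: Titanium-assisted opening of a 2,3-epoxy alcohol by a carboxylic acid (Caron–Sharpless opening): titanium held by O3 and the cis oxirane oxygen favours cleavage of the distal C5–O bond, which leads to a five-membered 3,4-diolate chelate, C5 is also an SN2-activated α-keto carbon, and backside attack of benzoate from the upper face inverts C5 to give the 4,5-trans pair (5S in the ketone).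

Step 10
Reactants: 14 dihydroxy keto dibenzoate
Product: 16 [(3R,4R,5R,6R)-5-benzoyloxy-3,4,6-trihydroxycyclohex-1-en-1-yl]methyl benzoate, via O4-bound diacetoxyborohydride 15 (not isolated)
Conditions: Me4NBH(OAc)3, MeCN/AcOH (1:1), −40 to −20 °C; aq sodium potassium tartrate work-up
Reagents that add atoms: none
Why: Hydroxyl-directed Evans–Saksena reduction: exchange of one acetate on boron for O4–H gives 15, which can pass hydride to C6 only across the lower face (axial attack in the half-chair with O4 axial), so O6 ends on the upper face, 1,3-anti to O4 and cis to the O5 benzoate (6R), while the reagent ignores esters and the C1=C2 bond and the acidic medium suppresses benzoyl migration.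

Compound list
1 | 2,5-dimethoxybenzyl alcohol | COc1ccc(OC)c(CO)c1 | starting material
2 | tert-butyldimethylsilyl chloride | CC(C)(C)[Si](C)(C)Cl | starting material
3 | tert-butyl[(2,5-dimethoxybenzyl)oxy]dimethylsilane | COc1ccc(OC)c(CO[Si](C)(C)C(C)(C)C)c1 | intermediate
4 | tert-butyldimethyl[(3,3,6,6-tetramethoxycyclohexa-1,4-dien-1-yl)methoxy]silane | CC(C)(C)[Si](C)(C)OCC1=CC(OC)(OC)C=CC1(OC)OC | intermediate
5 | 3-[(tert-butyldimethylsilyloxy)methyl]-4,4-dimethoxycyclohexa-2,5-dien-1-one | CC(C)(C)[Si](C)(C)OCC1=CC(=O)C=CC1(OC)OC | intermediate
6 | (5R)-5-(tert-butylperoxy)-6,6-dimethoxy-1-(TBSOCH2)cyclohexa-1,3-dien-3-olate, anion of the ion pair with the catalyst cation | CC(C)(C)[Si](C)(C)OCC1=CC([O-])=C[C@@H](OOC(C)(C)C)C1(OC)OC | intermediate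
7 | tert-butyl{[(4S,5R)-4,5-epoxy-6,6-dimethoxy-3-oxocyclohex-1-en-1-yl]methoxy}dimethylsilane | CC(C)(C)[Si](C)(C)OCC1=CC(=O)[C@@H](O2)[C@@H]2C1(OC)OC | intermediate
8 | (4S,5R)-4,5-epoxy-1-(hydroxymethyl)-6,6-dimethoxycyclohex-1-en-3-one | OCC1=CC(=O)[C@@H](O2)[C@@H]2C1(OC)OC | intermediate
9 | benzoyl chloride | O=C(Cl)c1ccccc1 | starting material
10 | [(4S,5R)-4,5-epoxy-6,6-dimethoxy-3-oxocyclohex-1-en-1-yl]methyl benzoate | O=C(OCC1=CC(=O)[C@@H](O2)[C@@H]2C1(OC)OC)c1ccccc1 | intermediate
11 | [(3R,4R,5R)-4,5-epoxy-3-hydroxy-6,6-dimethoxycyclohex-1-en-1-yl]methyl benzoate | O=C(OCC1=C[C@@H](O)[C@@H](O2)[C@@H]2C1(OC)OC)c1ccccc1 | intermediate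
12 | [(3R,4R,5R)-4,5-epoxy-3-hydroxy-6-oxocyclohex-1-en-1-yl]methyl benzoate | O=C(OCC1=C[C@@H](O)[C@@H](O2)[C@@H]2C1=O)c1ccccc1 | intermediate
13 | benzoic acid | OC(=O)c1ccccc1 | starting material
14 | [(3R,4R,5S)-5-benzoyloxy-3,4-dihydroxy-6-oxocyclohex-1-en-1-yl]methyl benzoate | O=C(OCC1=C[C@@H](O)[C@@H](O)[C@H](OC(=O)c2ccccc2)C1=O)c1ccccc1 | intermediate
15 | tetramethylammonium salt of the O4-bound diacetoxyborohydride of 14 | C[N+](C)(C)C.O=C(OCC1=C[C@@H](O)[C@@H](O[BH-](OC(C)=O)OC(C)=O)[C@H](OC(=O)c2ccccc2)C1=O)c1ccccc1 | intermediate
16 | [(3R,4R,5R,6R)-5-benzoyloxy-3,4,6-trihydroxycyclohex-1-en-1-yl]methyl benzoate | O=C(OCC1=C[C@@H](O)[C@@H](O)[C@H](OC(=O)c2ccccc2)[C@@H]1O)c1ccccc1 | target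

Total step count: 10. Longest linear sequence: 10 (fully linear from 1).

Steps most likely to fail

**Step 4.**
- Risk: too little discrimination between the two enantiofaces of the flat dienone, or turnover so slow that base-induced decomposition competes.
- Fallback (resolution in place of asymmetric induction), setting out from 5 and returning at 11. 5 is epoxidised without a chiral catalyst (t-BuOOH, DBU, CH2Cl2, 0 °C) to the racemic epoxy enone monoketal F1. This is taken through the operations of steps 5 to 7 to the racemic primary alcohol F2, the racemic O7 benzoate F3 and the racemic cis-epoxy alcohol F4.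
- F4 then undergoes lipase-catalysed kinetic resolution (Burkholderia cepacia lipase or Candida antarctica lipase B, vinyl acetate, MTBE, 30 °C). The enzyme is chosen by screening so that the antipode is acetylated to the (3S,4S,5S)-acetate F5. Conversion is taken slightly past one half, and the unreacted alcohol, separated by chromatography, is 11.

**Step 9.**
- Risk: attack of benzoate at C4 instead of C5, ester exchange or isopropoxide transfer at titanium, and dehydration of the β-hydroxy ketone followed by aromatisation.
- Fallback (oxygen first, acyl group later), setting out from 12 and returning at 14. The oxirane is hydrolysed (cat. H2SO4, THF/H2O, rt to 40 °C) to the 3,4,5-triol F6.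
- 2,2-Dimethoxypropane and cat. TsOH·H2O in acetone convert it into the 3,4-O-isopropylidene ketone F7. Only the isomer with a cis-3,4-diol (water entered at C5) can undergo this readily, so material opened at C4 is removed here.
- The single remaining hydroxyl O5 is benzoylated (9, pyridine, CH2Cl2, 0 °C) to the acetonide benzoate F8, and aqueous TFA in CH2Cl2 at 0 °C releases 14.

**Step 10.**
- Risk: hydride delivery to the upper face if the half-chair with axial O4 is not populated, which would mean poor facial selectivity, and drift of the benzoyl group from O5 to O6 or O4 during work-up.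
- Fallback (catalyst control in place of substrate direction), setting out from 14 and returning at 16. A Corey–Bakshi–Shibata reduction is run with the B-methyl oxazaborolidine derived from (R)-diphenylprolinol and catecholborane in toluene at −78 °C.
- The alkenyl flank C1 with its in-plane CH2OBz group acts as the large substituent, which puts hydride on the lower face of C6. No new compound arises (entry F0).

Further compounds
F1 | step 4 | racemic 7 (both cis-fused oxirane enantiomers) | CC(C)(C)[Si](C)(C)OCC1=CC(=O)[C@@H](O2)[C@@H]2C1(OC)OC.CC(C)(C)[Si](C)(C)OCC1=CC(=O)[C@H](O2)[C@H]2C1(OC)OC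
F2 | step 4 | racemic 8 | OCC1=CC(=O)[C@@H](O2)[C@@H]2C1(OC)OC.OCC1=CC(=O)[C@H](O2)[C@H]2C1(OC)OC
F3 | step 4 | racemic 10 | O=C(OCC1=CC(=O)[C@@H](O2)[C@@H]2C1(OC)OC)c1ccccc1.O=C(OCC1=CC(=O)[C@H](O2)[C@H]2C1(OC)OC)c1ccccc1
F4 | step 4 | racemic 11 (OH cis to the oxirane) | O=C(OCC1=C[C@@H](O)[C@@H](O2)[C@@H]2C1(OC)OC)c1ccccc1.O=C(OCC1=C[C@H](O)[C@H](O2)[C@H]2C1(OC)OC)c1ccccc1
F5 | step 4 | [(3S,4S,5S)-3-acetoxy-4,5-epoxy-6,6-dimethoxycyclohex-1-en-1-yl]methyl benzoate | O=C(OCC1=C[C@H](OC(C)=O)[C@H](O2)[C@H]2C1(OC)OC)c1ccccc1
F6 | step 9 | [(3R,4R,5S)-3,4,5-trihydroxy-6-oxocyclohex-1-en-1-yl]methyl benzoate | O=C(OCC1=C[C@@H](O)[C@@H](O)[C@H](O)C1=O)c1ccccc1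
F7 | step 9 | 3,4-O-isopropylidene derivative of F6 (O5 free) | O=C(OCC1=C[C@H]2OC(C)(C)O[C@H]2[C@H](O)C1=O)c1ccccc1
F8 | step 9 | O5 benzoate of F7 | O=C(OCC1=C[C@H]2OC(C)(C)O[C@H]2[C@H](OC(=O)c2ccccc2)C1=O)c1ccccc1
F0 | step 10 | none | none
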